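The constants used here are made up; the flask was simulated.

The pitfall I guarded against when you asked for a quick number was to count the speed-up of the step to target, a factor of 18 from coldest to hottest, as pure gain, when the burning of substrate to side product speeds up by 260 over the same span.

all flasks: substrate 0.10 M; gas 18 mM (held); time 2.5 min
- zeta: temperature 120 °C
- beta: temperature 80 °C
- alpha: temperature 100 °C
- theta: temperature 60 °C

- the flask that comes out highest in amount of target, in percent of the substrate charged, or "all alike" when all lie within 1.5 percentage points (zeta / beta / alpha / theta / all alike)
- target at the end, in percent of the substrate charged, zeta
- target at the end, in percent of the substrate charged, beta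
- target at the end, in percent of the substrate charged, alpha
- target at the end, in percent of the substrate charged, theta

- at the start none of reagent is dissolved
- at 80 °C the constants are as listed, elsewhere as the activation energies make them

    substrate + reagent → target (k1 = 1.92 /M/s, Ea1 = 52.0 kJ/mol)
    gas ⇌ reagent, rate k2*(csat - [reagent]) (k2 = 0.224 /s, csat = 18 mM)
    substrate → side product (k3 = 0.0257 /s, Ea3 = 101 kJ/mol)
    (constants at 80 °C)

I asked first what the end state must be: substrate that has gone has become either target or side product, so I treated each flask as a race between two clocks. One clock is the burn life, the reciprocal of the rate constant for side product. The other I called the wait, the time substrate needs on the reagent route, which is the sum of a chemical time, the reciprocal of the rate constant for target times 18 mM, and a delivery time, the charge divided by the full transfer rate of gas. At 80 °C the chemical time was 28.9 s and the delivery time 24.8 s, so the wait was 53.7 s; I held the delivery time fixed, since the transfer carries no activation energy. My rule was that the target share equals the burn life over burn life plus wait. Reckoning the wait from the full charge overstates it late in the run, while ignoring that reagent starts from zero understates it early, and I let these two errors stand against each other.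

In beta the burn life of 38.9 s gave 42.0%. In alpha a life of 6.16 s against a wait of 36.0 s gave 14.6%. In zeta a life of 1.18 s against a wait of 29.6 s gave 3.82%, and in that wait the delivery time was longer than the chemical time. In theta the life of 307 s against a wait of 109 s gave a share of 73.8%, but the clocks together left 15.5% of the substrate unconverted in my reckoning at 2.5 min, so I committed to 62.5% and named theta as highest.

The forecast also named theta, with 3.5% for zeta, 44% for beta, 16.5% for alpha and 62% for theta, holding that “heating mainly burns substrate and the coolest flask wins”.

The simulation gave theta as highest, with 3.62% in zeta, 45.6% in beta, 16.8% in alpha and 65.0% in theta.

I then took the wait to the neighbouring flask, a repeat of zeta at 105 °C with the same charge and time. Its wait came to 33.8 s and its burn life to 4.00 s, which made a target share of 10.6%. The simulated neighbour ended with 12.0% target and 0% of its substrate left.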